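**Plan**

1. The retrosynthesis first cuts the two aryl ether bonds of the dioxane, O-3–C1 and O-2–C5 (guaiane numbering for the sesquiterpene half), as a retro-hetero-Diels–Alder reaction. This gives the o-quinone of 6-oxopristimerol (from commercial pristimerin) and (7R,10R)-guaia-1(5),3,11-triene.
2. It then returns the C1–C10 bond of the seven-membered ring to C5. This contracts that ring to the six-membered ring of a spiro[4.5]deca-1,3-diene (a cyclopentadiene spiro-fused to a p-menthane ring), which is cut back to trans-dihydrocarvone.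
3. Enabling feature: the O-bearing carbons C1 and C5 together with C3=C4 put the five-membered ring C1–C5 at the cyclopentadiene oxidation level. The 5/7 diene is therefore the hydrogen-shift-stabilised product of a [1,5]-carbon shift in a spirodiene whose spiro atom C5 lies between C4(Me) and the unsubstituted terminus C1.
4. Forward order: (R)-carvone → trans-dihydrocarvone → Wittig/Claisen (quaternary carbon) → Wacker/aldol (spiro five-membered ring) → enol triflate/reduction (spirodiene) → thermal enlargement of the six- to the seven-membered ring → quinone hetero-Diels–Alder reaction (dioxane ring last).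
5. Stereochemistry: C7 comes from carvone; C10 is set by thermodynamic protonation and retained in the suprafacial shift; C1/C5 are set by cycloaddition anti to the C10 methyl group; all triterpene centres come from pristimerin.

Key step: step 8

Remark: pristimerin is taken as a commercial starting material (it is sold as an isolated natural product), so the triterpene half is not built from smaller pieces.
Remark: the quaternary (later spiro) carbon, the adjacent CHMe carbon and the transient C1–H centre are formed as mixtures; all are erased by the end of step 8 and carry no descriptor in the SMILES.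

**Step 1**
Reactants: 1 (R)-(−)-carvone
Product: 3 (2R,5R)-2-methyl-5-(prop-1-en-2-yl)cyclohexan-1-one (trans-dihydrocarvone), via lithium enolate 2 (not isolated)
Conditions: LiBH(s-Bu)3 (L-Selectride), THF, −78 °C; H2O; then NaOMe (cat.), MeOH, rt; chromatography
Reagents that add atoms: none
Why: Conjugate hydride reduction of the β-unsubstituted enone should give the enolate without touching the isopropenyl group, and base equilibration of the α-methyl ketone should place methyl and isopropenyl both equatorial (2,5-trans, new centre 2R under thermodynamic control).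

**Step 2**
Reactants: 3 trans-dihydrocarvone
Product: 4 (2R,5R)-1-(methoxymethylidene)-2-methyl-5-(prop-1-en-2-yl)cyclohexane (E/Z mixture)
Conditions: Ph3P(CH2OMe)Cl, KOtBu, THF, 0 °C → rt
Reagents that add atoms: (methoxymethyl)triphenylphosphonium chloride, COC[P+](c1ccccc1)(c1ccccc1)c1ccccc1.[Cl-]
Why: Wittig methoxymethylenation of the ketone should give the one-carbon-homologated enol ether (both geometries serve), after which the methyl-bearing centre can no longer epimerise.

**Step 3**
Reactants: 4 methyl enol ether; 5 (E)-but-2-en-1-ol (crotyl alcohol)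
Product: 8 (2R,5R)-1-(but-3-en-2-yl)-2-methyl-5-(prop-1-en-2-yl)cyclohexane-1-carbaldehyde, via methyl crotyl acetal 6 (not isolated), via crotyl enol ether 7 (not isolated)
Conditions: 5 (5 equiv), EtCO2H (cat.), o-xylene, 140–150 °C, MeOH distilled off
Reagents that add atoms: none
Why: Acid-catalysed alkoxy exchange should give the crotyl enol ether, whose [3,3]-sigmatropic Claisen rearrangement forms the quaternary carbon bearing CHO and the 1-methylallyl group; both new centres form as mixtures and are erased later.

**Step 4**
Reactants: 8 quaternary aldehyde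
Product: 9 (2R,5R)-2-methyl-1-(3-oxobutan-2-yl)-5-(prop-1-en-2-yl)cyclohexane-1-carbaldehyde
Conditions: PdCl2 (10 mol %), CuCl (1 equiv, reoxidised by O2), O2 (1 atm), DMF/H2O, rt
Reagents that add atoms: water, O
Why: Tsuji–Wacker oxidation is Markovnikov-selective for the monosubstituted vinyl group and should leave the 1,1-disubstituted isopropenyl group and the non-enolisable aldehyde untouched, as in the standard route to 4,4-disubstituted cyclopentenones.

**Step 5**
Reactants: 9 keto aldehyde
Product: 11 (6R,9R)-1,6-dimethyl-9-(prop-1-en-2-yl)spiro[4.5]dec-3-en-2-one, via aldol 10 (not isolated)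
Conditions: KOH, MeOH/THF/H2O, 60 °C
Reagents that add atoms: none
Why: In this intramolecular aldol condensation only the methyl-ketone CH3 enolate can reach the neopentyl aldehyde (five-membered ring, exo-trig closure), and dehydration of the aldol should give the conjugated spiro cyclopentenone.

**Step 6**
Reactants: 11 spiro enone
Product: 13 (6R,9R)-1,6-dimethyl-9-(prop-1-en-2-yl)spiro[4.5]deca-1,3-dien-2-yl trifluoromethanesulfonate, via potassium dienolate 12 (not isolated)
Conditions: KN(SiMe3)2, THF, −78 °C; PhNTf2, −78 → 0 °C; 1 M HCl wash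
Reagents that add atoms: N-phenylbis(trifluoromethanesulfonimide), O=S(=O)(N(c1ccccc1)S(=O)(=O)C(F)(F)F)C(F)(F)F
Why: The only enolisable position is the α′ CHMe, so deprotonation should give the cross-conjugated dienolate, which is O-sulfonylated to the cyclopentadienyl triflate (enol triflate formation).

**Step 7**
Reactants: 13 spiro dienyl triflate
Product: 14 (6R,9R)-1,6-dimethyl-9-(prop-1-en-2-yl)spiro[4.5]deca-1,3-diene
Conditions: Pd(OAc)2 (5 mol %), PPh3, HCO2H, Bu3N, DMF, 50 °C
Reagents that add atoms: none
Why: Palladium-catalysed formate reduction of the enol triflate (oxidative addition to zerovalent palladium, decarboxylation of formate, reductive elimination) should replace OTf by H without touching the diene or the isopropenyl group; the 5,5-disubstituted cyclopentadiene cannot tautomerise.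

**Step 8**
Reactants: 14 spiro diene
Product: 16 (7R,10R)-guaia-1(5),3,11-triene, via guaia-2,4,11-triene 15 (not isolated)
Conditions: PhMe (0.02 M, degassed), BHT (cat.), base-washed steel flow coil, 280 °C
Reagents that add atoms: none
Why: On heating, the σ-bond between the spiro carbon C5 and the methyl-bearing ring carbon C10 should migrate suprafacially across the cyclopentadiene to the unsubstituted terminus C1 ([1,5]-sigmatropic carbon shift), so that the six-membered ring C5–C6–C7–C8–C9–C10 takes up C1 and becomes the seven-membered ring; the 1H-diene 15 then equilibrates by fast [1,5]-hydrogen shifts to the fully alkyl-substituted cyclopentadiene 16. The closest known reaction is the thermal isomerisation of spiro[4.4]nona-1,3-diene and of 5,5-dialkylcyclopentadienes to ring-fused or 1,5-dialkyl cyclopentadienes. No ring is closed by a new bond between remote atoms: the cycloheptene arises by one-carbon ring enlargement (a formal 1,2-shift) within a concerted six-electron transition state, and the cyclopentadiene is kept. No lasting stereocentre is created: C10 migrates with retention, C7 is not touched, and the spiro centre and the transient C1–H centre are both erased, which is why both spiro epimers converge. The step needs migration of C10 and not C6, and to C1 and not C4: the secondary carbon C10 is the better migrating group than the primary C6, and C1–H is the less hindered terminus and the only one whose product can drain off by hydrogen shift, whereas a shift to C4 gives a reversible quaternary isomer.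

**Step 9**
Reactants: 17 pristimerin
Product: 19 pristimerol diacetate, via pristimerol 18 (not isolated)
Conditions: Zn dust, Ac2O, pyridine, rt
Reagents that add atoms: acetic anhydride, CC(=O)OC(C)=O
Why: Zinc should reduce the quinone methide (aromatising ring A and giving C6H2), and the air-sensitive catechol is trapped in the same flask as its diacetate (reductive acetylation).

**Step 10**
Reactants: 19 pristimerol diacetate
Product: 20 6-oxopristimerol diacetate
Conditions: Mn(OAc)3·2H2O (10 mol %), t-BuOOH (in decane), 3 Å MS, EtOAc, rt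
Reagents that add atoms: tert-butyl hydroperoxide, CC(C)(C)OO
Why: C6 is the only CH2 that is both benzylic and allylic (to C7=C8), so manganese-catalysed hydroperoxide allylic oxidation should convert it into the ketone while the acetates protect ring A from oxidation.

**Step 11**
Reactants: 20 6-oxopristimerol diacetate
Product: 21 6-oxopristimerol
Conditions: p-TsOH·H2O (cat.), MeOH/CH2Cl2, 40 °C, Ar
Reagents that add atoms: none
Why: Acid-catalysed methanolysis (transesterification) should remove the two aryl acetates without exposing the catechol to base and air, while the hindered tertiary methyl ester survives.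

**Step 12**
Reactants: 21 6-oxopristimerol; 16 (7R,10R)-guaia-1(5),3,11-triene
Product: 23 CNP0317749.1 (target), via o-quinone 22 (not isolated)
Conditions: Ag2O (3 equiv), 4 Å MS, 16 (3 equiv), PhH, dark, 45 °C
Reagents that add atoms: none
Why: Ag2O should dehydrogenate the catechol to the o-quinone, whose O=C–C=O unit adds as a heterodiene across the tetrasubstituted C1=C5 bond of 16 (inverse-electron-demand hetero-Diels–Alder reaction, closing the dioxane), with the more electrophilic O-3 (its partner O-2 gains phenoxide character para to the C6 ketone) bonding to the diene terminus C1 while charge at C5 is allyl-stabilised, and with approach anti to the pseudoaxial C10 methyl group setting C1 and C5 as (1S,5S).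

**Compound list**

1 | (R)-(−)-carvone | CC1=CC[C@H](CC1=O)C(C)=C | starting material
2 | lithium enolate of dihydrocarvone | [Li+].[O-]C1=C(C)CC[C@H](C1)C(C)=C | intermediate
3 | (2R,5R)-2-methyl-5-(prop-1-en-2-yl)cyclohexan-1-one (trans-dihydrocarvone) | C[C@@H]1CC[C@H](CC1=O)C(C)=C | intermediate
4 | (2R,5R)-1-(methoxymethylidene)-2-methyl-5-(prop-1-en-2-yl)cyclohexane (E/Z) | COC=C1C[C@@H](CC[C@H]1C)C(C)=C | intermediate
5 | (E)-but-2-en-1-ol (crotyl alcohol) | C/C=C/CO | starting material
6 | methyl crotyl acetal of the homologated aldehyde | COC(OC/C=C/C)C1C[C@@H](CC[C@H]1C)C(C)=C | intermediate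
7 | crotyl enol ether (E/Z at the enol ether) | C/C=C/COC=C1C[C@@H](CC[C@H]1C)C(C)=C | intermediate
8 | (2R,5R)-1-(but-3-en-2-yl)-2-methyl-5-(prop-1-en-2-yl)cyclohexane-1-carbaldehyde (mixture at C1 and at the butenyl CH) | O=CC1(C(C)C=C)C[C@@H](CC[C@H]1C)C(C)=C | intermediate
9 | (2R,5R)-2-methyl-1-(3-oxobutan-2-yl)-5-(prop-1-en-2-yl)cyclohexane-1-carbaldehyde | O=CC1(C(C)C(C)=O)C[C@@H](CC[C@H]1C)C(C)=C | intermediate
10 | (6R,9R)-4-hydroxy-1,6-dimethyl-9-(prop-1-en-2-yl)spiro[4.5]decan-2-one (aldol) | O=C1CC(O)C2(C1C)C[C@@H](CC[C@H]2C)C(C)=C | intermediate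
11 | (6R,9R)-1,6-dimethyl-9-(prop-1-en-2-yl)spiro[4.5]dec-3-en-2-one | O=C1C=CC2(C1C)C[C@@H](CC[C@H]2C)C(C)=C | intermediate
12 | potassium dienolate of 11 | [K+].[O-]C1=C(C)C2(C=C1)C[C@@H](CC[C@H]2C)C(C)=C | intermediate
13 | (6R,9R)-1,6-dimethyl-9-(prop-1-en-2-yl)spiro[4.5]deca-1,3-dien-2-yl trifluoromethanesulfonate | CC1=C(OS(=O)(=O)C(F)(F)F)C=CC12C[C@@H](CC[C@H]2C)C(C)=C | intermediate
14 | (6R,9R)-1,6-dimethyl-9-(prop-1-en-2-yl)spiro[4.5]deca-1,3-diene | CC1=CC=CC12C[C@@H](CC[C@H]2C)C(C)=C | intermediate
15 | (7R,10R)-guaia-2,4,11-triene (C1–H, either configuration) | CC1=C2C[C@@H](CC[C@@H](C)C2C=C1)C(C)=C | intermediate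
16 | (7R,10R)-guaia-1(5),3,11-triene; (5R,8R)-3,8-dimethyl-5-(prop-1-en-2-yl)-1,4,5,6,7,8-hexahydroazulene | CC1=CCC2=C1C[C@@H](CC[C@H]2C)C(C)=C | intermediate
17 | pristimerin; methyl 3-hydroxy-2-oxo-24-norfriedela-1(10),3,5,7-tetraen-29-oate | O=C1C=C2C(C(C)=C1O)=CC=C1[C@@]2(C)CC[C@@]2(C)[C@@H]3C[C@](C)(C(=O)OC)CC[C@]3(C)CC[C@]12C | starting material
18 | pristimerol; methyl 2,3-dihydroxy-24-norfriedela-1,3,5(10),7-tetraen-29-oate | Oc1cc2c(c(C)c1O)CC=C1[C@@]2(C)CC[C@@]2(C)[C@@H]3C[C@](C)(C(=O)OC)CC[C@]3(C)CC[C@]12C | intermediate
19 | pristimerol diacetate | CC(=O)Oc1cc2c(c(C)c1OC(C)=O)CC=C1[C@@]2(C)CC[C@@]2(C)[C@@H]3C[C@](C)(C(=O)OC)CC[C@]3(C)CC[C@]12C | intermediate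
20 | 6-oxopristimerol diacetate | CC(=O)Oc1cc2c(c(C)c1OC(C)=O)C(=O)C=C1[C@@]2(C)CC[C@@]2(C)[C@@H]3C[C@](C)(C(=O)OC)CC[C@]3(C)CC[C@]12C | intermediate
21 | 6-oxopristimerol; methyl 2,3-dihydroxy-6-oxo-24-norfriedela-1,3,5(10),7-tetraen-29-oate | Oc1cc2c(c(C)c1O)C(=O)C=C1[C@@]2(C)CC[C@@]2(C)[C@@H]3C[C@](C)(C(=O)OC)CC[C@]3(C)CC[C@]12C | intermediate
22 | 6-oxopristimerol o-quinone; methyl 2,3,6-trioxo-24-norfriedela-1(10),4,7-trien-29-oate | O=C1C=C2C(=C(C)C1=O)C(=O)C=C1[C@@]2(C)CC[C@@]2(C)[C@@H]3C[C@](C)(C(=O)OC)CC[C@]3(C)CC[C@]12C | intermediate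
23 | CNP0317749.1; cis-fused 1,4-benzodioxane with triterpene O-3 on C1 and O-2 on C5 of the (1S,5S,7R,10R)-guaia-3,11-diene unit | C=C(C)[C@@H]1CC[C@@H](C)[C@@]23CC=C(C)[C@]2(C1)Oc1cc2c(c(C)c1O3)C(=O)C=C1[C@@]2(C)CC[C@@]2(C)[C@@H]3C[C@](C)(C(=O)OC)CC[C@]3(C)CC[C@]12C | target

**Step count and risks**

Total steps: 12. Longest linear sequence: 9 steps (steps 1–8 and 12, from (R)-carvone).

Steps most likely to fail:

1. Step 8. The risks are competing migration of the primary ring carbon C6 or migration to the methyl-bearing terminus C4 (constitutional isomers of the hydroazulene), thermal ene or cycloaddition reactions of the isopropenyl group, and dimerisation at the temperature needed. Fallback (cationic instead of pericyclic ring enlargement): setting out from enone 11, Luche reduction (NaBH4, CeCl3·7H2O, MeOH, 0 °C) would give the spiro allylic alcohol F1. This would be converted (MsCl, Et3N, CH2Cl2, −40 °C) into the allylic mesylate F2 and ionised without purification in 2,6-lutidine-buffered (CF3)2CHOH at 0 °C. The allyl cation carries positive charge at C1 next to the spiro carbon, so a Wagner–Meerwein 1,2-shift of C10 should enlarge the six-membered ring, and loss of H-4 would give 15, which tautomerises to 16, where the route is rejoined. Simple elimination would give 14, which can be recycled through step 8.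

2. Step 12. The risks are poor site selectivity between the two double bonds of the cyclopentadiene (cycloaddition at the less hindered C3=C4 bond), migration of the diene double bonds by hydrogen shift before cycloaddition, wrong facial selectivity, and ene-type hydrogen abstraction by the quinone. Fallback (C3=C4 carried as a blocked, deactivated enol triflate): setting out from enone 11, soft enolisation (Me3SiOTf, Et3N, CH2Cl2, 0 °C) would give the trimethylsilyl dienol ether F3. The same thermal [1,5]-shift as in step 8 would give 3-(trimethylsilyloxy)guaia-1(5),3,11-triene F4, in which the silyloxy group also fixes the diene tautomer. MeLi then PhNTf2 (THF, 0 °C) would give guaia-1(5),3,11-trien-3-yl triflate F5, so that quinone 22 (from 21 and Ag2O as in step 12) can add only across C1=C5 to give the adduct triflate F6. Formate reduction (Pd(OAc)2, PPh3, HCO2H, Bu3N, DMF) would remove the triflate and rejoin the route at 23.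

3. Step 4. The risks are slow or anti-Markovnikov oxidation at the branched, neopentyl-type vinyl group and competing oxidation or isomerisation of the isopropenyl group. Fallback (metathesis instead of Wacker/aldol): setting out from aldehyde 8, addition of CH2=CHMgBr (THF, −78 °C) would give the allylic alcohol F7 and Dess–Martin oxidation the vinyl ketone F8. Ring-closing metathesis with the second-generation Grubbs catalyst (CH2Cl2, 40 °C; the 1,1-disubstituted isopropenyl group reacts more slowly) would give the isomeric spiro enone F9. γ-Deprotonation and triflation (KN(SiMe3)2, PhNTf2, THF, −78 °C) would give the isomeric dienyl triflate F10, and formate reduction as in step 7 would rejoin the route at 14.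

**Further compounds**

F1 | step 8 | (6R,9R)-1,6-dimethyl-9-(prop-1-en-2-yl)spiro[4.5]dec-3-en-2-ol | OC1C=CC2(C1C)C[C@@H](CC[C@H]2C)C(C)=C
F2 | step 8 | (6R,9R)-1,6-dimethyl-9-(prop-1-en-2-yl)spiro[4.5]dec-3-en-2-yl methanesulfonate | CS(=O)(=O)OC1C=CC2(C1C)C[C@@H](CC[C@H]2C)C(C)=C
F3 | step 12 | (6R,9R)-1,6-dimethyl-9-(prop-1-en-2-yl)-2-(trimethylsilyloxy)spiro[4.5]deca-1,3-diene | CC1=C(O[Si](C)(C)C)C=CC12C[C@@H](CC[C@H]2C)C(C)=C
F4 | step 12 | (7R,10R)-3-(trimethylsilyloxy)guaia-1(5),3,11-triene | CC1=C(O[Si](C)(C)C)CC2=C1C[C@@H](CC[C@H]2C)C(C)=C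
F5 | step 12 | (7R,10R)-guaia-1(5),3,11-trien-3-yl trifluoromethanesulfonate | CC1=C(OS(=O)(=O)C(F)(F)F)CC2=C1C[C@@H](CC[C@H]2C)C(C)=C
F6 | step 12 | 3-(trifluoromethanesulfonyloxy) derivative of 23 (triflate on C3 of the guaiane unit) | C=C(C)[C@@H]1CC[C@@H](C)[C@@]23CC(OS(=O)(=O)C(F)(F)F)=C(C)[C@]2(C1)Oc1cc2c(c(C)c1O3)C(=O)C=C1[C@@]2(C)CC[C@@]2(C)[C@@H]3C[C@](C)(C(=O)OC)CC[C@]3(C)CC[C@]12C
F7 | step 4 | 1-[(2R,5R)-1-(but-3-en-2-yl)-2-methyl-5-(prop-1-en-2-yl)cyclohexyl]prop-2-en-1-ol | C=CC(O)C1(C(C)C=C)C[C@@H](CC[C@H]1C)C(C)=C
F8 | step 4 | 1-[(2R,5R)-1-(but-3-en-2-yl)-2-methyl-5-(prop-1-en-2-yl)cyclohexyl]prop-2-en-1-one | C=CC(=O)C1(C(C)C=C)C[C@@H](CC[C@H]1C)C(C)=C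
F9 | step 4 | (6R,9R)-4,6-dimethyl-9-(prop-1-en-2-yl)spiro[4.5]dec-2-en-1-one | O=C1C=CC(C)C12C[C@@H](CC[C@H]2C)C(C)=C
F10 | step 4 | (6R,9R)-4,6-dimethyl-9-(prop-1-en-2-yl)spiro[4.5]deca-1,3-dien-1-yl trifluoromethanesulfonate | CC1=CC=C(OS(=O)(=O)C(F)(F)F)C12C[C@@H](CC[C@H]2C)C(C)=C
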